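**Assumption:** Rh2(PTTL)4 is taken to favour one C2 configuration in the insertion; the catalyst enantiomer that gives the 2S product would be chosen by trial.

## Structural features

Compound 16 is a flavanone. A 1,3,5-trioxygenated benzene ring A is fused through C4a–C8a to a dihydropyranone ring C (O1, C2, C3, C4 ketone), and ring B, a 2',4'-dihydroxyphenyl group, sits on C2. Ring A carries free hydroxyls at C5 and C7 and a prenyl chain at C8, next to O1. Ring B carries a reverse prenyl (2-methylbut-3-en-2-yl) group at C5', ortho to the 4'-OH. C2 (S) is the only stereocentre, so no neighbouring centre can relay its configuration and a reagent must set it. The molecule is fragile in three ways: base opens ring C by retro-oxa-Michael reaction and racemises C2, acid closes the prenyl group onto the 7-OH and the reverse prenyl group onto the 4'-OH, and the two alkenes rule out hydrogenolysis. The real difficulty is to set C2 late and under neutral conditions on a skeleton whose two different C5 units have been placed regiospecifically on two polyphenolic rings. The key step exploits the fact that C2 is a CH bonded to O1 and ring B while C3 is a CH2 next to the C4 ketone. A carbene at C3 can therefore insert into a benzylic C–H of an O1–CH2–ring B ether, closing ring C at the ketone oxidation level and creating C2 in one operation.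

## Logic of the disconnections

**16 to 15.** No skeletal bond is cut; the four phenolic O–H bonds of 16 become O–Si bonds (triisopropylsilyl on O5, O7, O2' and O4'). Free phenols would quench a metal carbene by O–H insertion and would interfere with the enolate chemistry before it. The gain is one uniform, fluoride-labile protecting group for the whole route. The forward step must cleave four aryl silyl ethers with neither base strong enough to open ring C nor acid strong enough to cyclise the side chains.

**15 to 14.** The C2–C3 bond is cut. This opens ring C and erases the only stereocentre: C2 becomes the prochiral CH2 of a benzyl ether on O1, and C3 becomes a diazo carbon beside the C4 ketone. A chiral bicyclic ketone is reduced to an achiral diaryl system joined by one O–CH2 link. The forward step must choose one of two enantiotopic benzylic hydrogens and must prefer C–H insertion to attack on the ether oxygens. The spectator groups of 14 were chosen for this step. Ring B carries triisopropylsilyl rather than smaller silyl groups because an ortho-silyloxy benzyl alkoxide passes a small silyl group from the aryl to the benzylic oxygen, and a small aryl silyl ether is also less secure towards the amide base and the phenol-alkylation conditions used earlier. The O5 group is the same bulky silyl ether, which screens that oxygen from the carbene.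

**14 to 12.** The C3=N bond of the diazo group is cut, leaving the methyl ketone that 1 already contains, so no one-carbon homologation with diazomethane is needed. The forward step must activate the methyl group for diazo transfer without harming four silyl ethers and two alkenes, which is done with a temporary trifluoroacetyl group.

**12 to 4 and 11.** The O1–CH2 bond is cut. This is the convergent cut: it gives two aromatic halves of similar size, each carrying its own C5 unit. The forward step must alkylate a hindered, chelated phenol. Which hydroxyl of 4 is free decides that the prenyl group ends at C8 and not at C6. The electrophile is the alcohol 11, activated in the flask, because a 2,4-dioxygenated benzyl halide ionises and self-condenses easily.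

**11 to 10 to 9.** The benzylic C–H bond is cut (alcohol back to aldehyde), then the O4'–Si bond. The aldehyde is the native function of 5 and is needed to steer the earlier chemistry. The forward steps must silylate a phenol beside a quaternary carbon and reduce the aldehyde without silyl migration.

**9 to 7 (through 8).** The C5'–C(CH3)2 bond is cut and the O4'–CH2 bond is reformed, the retron of an aromatic Claisen rearrangement. This replaces a hard aryl–quaternary carbon bond by a simple O-alkylation. The forward step must deliver the allyl unit to C5' and not C3', and the freed phenol must not rearrange further.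

**7 to 6 to 5 and 2.** The O2'–Si bond and then the O4'–CH2 bond are cut. The forward steps must alkylate O4' in the presence of O2' and then cap O2'.

**4 to 3 to 1 and 2.** The O5–Si and O7–Si bonds and then the C8–CH2 bond are cut. The forward steps must mono-alkylate 1 at carbon and then silylate two of three hydroxyls of 3, leaving free only the one flanked by the prenyl and acetyl groups.

## Other disconnections considered

**Alternative 1:** The cut is O1–C8a. The diol aryl triflate A2 would be closed to the flavan-4-ol A1 by intramolecular aryl ether formation with Pd2(dba)3 (zerovalent palladium), a di-tert-butyl biaryl phosphine and Cs2CO3.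
- In favour: C2 is a carbinol centre set before ring closure by ordinary carbonyl chemistry and is not touched when the C–O bond forms. The C4 hydroxyl cannot compete because it would give a four-membered ring. No diazo compound is needed.
- Against: the triflate of A2 sits between the 8-prenyl group and the side chain on a ring with two more oxygen donors, a poor case for oxidative addition. The palladium-bound secondary benzylic alkoxide can undergo β-hydride elimination instead of reductive elimination. A1 is at the wrong oxidation level, and its four methoxymethyl ethers need acid for removal, which invites cyclisation of both C5 side chains onto their neighbouring phenols.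
- On structure: it needs a ring A with three differentiated oxygens and two stereocentres, one of which is discarded; the chosen plan needs neither.
- On mechanism: a two-electron cross-coupling with retention at C2 is better than the chosen plan for the security of the C2 configuration, since no enantiotopic-group selection is asked of the ring-forming step.
- On step economy: it is worse, with an oxidation and an acidic deprotection after closure and a longer way to A2.

**Alternative 2:** The cuts are O1–C2 and C3–C4. The salicylaldehyde A4, HC(OMe)3 and a chiral phosphoric acid would give a methoxy-substituted ortho-quinone methide cation that adds the 2-hydroxystyrene A5 to give the 4-methoxyflavan A3.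
- In favour: two bonds, ring C and the C2 stereocentre would form in one step from two fragments of similar size. On convergence and bonds formed per step this alternative is better than the chosen plan.
- Against: A3 is not at the ketone oxidation level. C4 would have to be oxidised from a benzylic methyl ether in the presence of two very electron-rich rings, a free phenol and two alkenes, and the C4 stereocentre is wasted. The Brønsted acid medium threatens the prenyl groups and silyl ethers, A5 is prone to acid-induced oligomerisation, and the formyl group of A4 is crowded by the ortho silyloxy group.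
- On structure: it builds more per step but delivers the wrong functional group at C4.
- On mechanism: a stepwise cationic cycloaddition steered by ion pairing and the free 2'-OH is, like the carbene insertion, purely catalyst-controlled, so the two are equal in having no substrate bias to rely on.
- On step economy: the way to A4 and A5 is about as long as the way to 14, but two or three steps follow A3 against one after 15, so no net gain is expected.

**Alternative 3:** The cut is C4–C4a. The acid A7, activated as its mixed anhydride with trifluoroacetic anhydride, would acylate C4a to give the flavanone A6.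
- In favour: A6 is at the ketone oxidation level, equal to the chosen plan on that point. Ring A has only one free position ortho to O1, so the site of closure is unambiguous; this is better than the chosen plan, where insertion must outrun ylide formation. No transition metal is needed.
- Against: the acidic, strongly electrophilic medium can protonate the prenyl and reverse prenyl alkenes and loosen aryl silyl ethers. The activated β-aryloxy acid can lose the aryloxide by β-elimination. The C2–O bond, benzylic to an oxygenated ring B, can ionise with loss of configuration. The acetates that temper this need base for removal, which endangers C2 in the final flavanone. The stereocentre must be made earlier by joining a hindered phenol to a secondary benzylic carbon, which moves the stereochemical problem without making it easier.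
- On structure: one bond is formed, as in the chosen plan, but with two kinds of protecting group.
- On mechanism: electrophilic aromatic substitution is more predictable in site selectivity but exposes C2 to conditions that can erode it, whereas the carbene insertion creates C2 in the last skeletal step under neutral conditions.
- On step economy: comparable before the closure, one more deprotection mode after it.

Key step: step 10

## Route

Step 1
Reactants: 1 2,4,6-trihydroxyacetophenone; 2 prenyl bromide (1-bromo-3-methylbut-2-ene)
Product: 3 1-[2,4,6-trihydroxy-3-(3-methylbut-2-en-1-yl)phenyl]ethanone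
Conditions: 2 (1.0 equiv), KOH (10% aq.), 0 °C → rt
Reagents that add atoms: none
Why: C-alkylation of the phloroglucinol polyanion (Friedel–Crafts-type alkylation of an ambident phenoxide); water favours attack through carbon, the two free ring carbons are equivalent, and limiting 2 should hold back a second alkylation.

Step 2
Reactants: 3 1-[2,4,6-trihydroxy-3-(3-methylbut-2-en-1-yl)phenyl]ethanone
Product: 4 1-[2-hydroxy-3-(3-methylbut-2-en-1-yl)-4,6-bis(triisopropylsilyloxy)phenyl]ethanone
Conditions: TIPSCl (2.2 equiv), imidazole, DMAP (cat.), DMF, 0 °C → rt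
Reagents that add atoms: triisopropylsilyl chloride, CC(C)[Si](Cl)(C(C)C)C(C)C
Why: Regioselective phenol silylation; the para hydroxyl (most acidic, not chelated) and the less hindered ortho hydroxyl should react, while the hydroxyl flanked by the prenyl and acetyl groups stays hydrogen-bonded to the carbonyl and is too shielded for the bulky silyl chloride.

Step 3
Reactants: 5 2,4-dihydroxybenzaldehyde; 2 prenyl bromide (1-bromo-3-methylbut-2-ene)
Product: 6 2-hydroxy-4-(3-methylbut-2-en-1-yloxy)benzaldehyde
Conditions: 2 (1.0 equiv), K2CO3 (1.0 equiv), acetone, rt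
Reagents that add atoms: none
Why: Williamson ether synthesis; the 2-OH is tied up in the hydrogen bond to the formyl group and is the weaker acid, so one equivalent of base and bromide should alkylate O4 only.

Step 4
Reactants: 6 2-hydroxy-4-(3-methylbut-2-en-1-yloxy)benzaldehyde
Product: 7 4-(3-methylbut-2-en-1-yloxy)-2-(triisopropylsilyloxy)benzaldehyde
Conditions: TIPSCl, imidazole, DMF, rt
Reagents that add atoms: triisopropylsilyl chloride, CC(C)[Si](Cl)(C(C)C)C(C)C
Why: Silylation of the chelated phenol; capping O2 removes the chelate that would steer the coming rearrangement to C3 and puts a bulky group next to that position.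

Step 5
Reactants: 7 4-(3-methylbut-2-en-1-yloxy)-2-(triisopropylsilyloxy)benzaldehyde
Product: 9 4-hydroxy-5-(2-methylbut-3-en-2-yl)-2-(triisopropylsilyloxy)benzaldehyde, via trimethylsilyl ether 8 (not isolated)
Conditions: N,O-bis(trimethylsilyl)acetamide (2 equiv), PhNEt2, 180 °C, sealed tube; then 1 M aq. HCl, THF, 0 °C
Reagents that add atoms: N,O-bis(trimethylsilyl)acetamide, CC(=N[Si](C)(C)C)O[Si](C)(C)C (its Me3Si group is held in 8 only)
Why: Aromatic Claisen rearrangement ([3,3]-sigmatropic shift with allylic inversion, so O-prenyl becomes C-1,1-dimethylallyl) followed by tautomerisation; C5 should be preferred because C3 is wedged between two oxygen substituents and C5 lies para to the O2 donor, and silylation of the phenol as it forms blocks abnormal Claisen rearrangement and ring closure onto the alkene before the labile trimethylsilyl ether is hydrolysed on work-up.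

Step 6
Reactants: 9 4-hydroxy-5-(2-methylbut-3-en-2-yl)-2-(triisopropylsilyloxy)benzaldehyde
Product: 10 5-(2-methylbut-3-en-2-yl)-2,4-bis(triisopropylsilyloxy)benzaldehyde
Conditions: TIPSOTf, 2,6-lutidine, CH2Cl2, 0 °C
Reagents that add atoms: triisopropylsilyl trifluoromethanesulfonate, CC(C)[Si](OS(=O)(=O)C(F)(F)F)(C(C)C)C(C)C
Why: Silyl triflate silylation of a phenol hindered by the ortho quaternary carbon; the aldehyde cannot enolise and the hindered base keeps the medium free of acid that could cyclise the phenol onto the alkene.

Step 7
Reactants: 10 5-(2-methylbut-3-en-2-yl)-2,4-bis(triisopropylsilyloxy)benzaldehyde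
Product: 11 [5-(2-methylbut-3-en-2-yl)-2,4-bis(triisopropylsilyloxy)phenyl]methanol
Conditions: NaBH4, THF–MeOH, 0 °C
Reagents that add atoms: none
Why: Hydride reduction of the aldehyde; the bulky triisopropylsilyl group on O2 should resist the aryl-to-benzyl O-to-O silyl shift through the alkoxide that a smaller silyl group would undergo.

Step 8
Reactants: 4 1-[2-hydroxy-3-(3-methylbut-2-en-1-yl)-4,6-bis(triisopropylsilyloxy)phenyl]ethanone; 11 [5-(2-methylbut-3-en-2-yl)-2,4-bis(triisopropylsilyloxy)phenyl]methanol
Product: 12 1-{2-[5-(2-methylbut-3-en-2-yl)-2,4-bis(triisopropylsilyloxy)benzyloxy]-3-(3-methylbut-2-en-1-yl)-4,6-bis(triisopropylsilyloxy)phenyl}ethanone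
Conditions: PPh3, DIAD, toluene, 0 °C → rt
Reagents that add atoms: none
Why: Mitsunobu etherification of a primary benzylic alcohol with an acidic ortho-acyl phenol under neutral conditions, which avoids isolating the labile electron-rich benzyl halide and any basic medium that could move silyl groups.

Step 9
Reactants: 12 1-{2-[5-(2-methylbut-3-en-2-yl)-2,4-bis(triisopropylsilyloxy)benzyloxy]-3-(3-methylbut-2-en-1-yl)-4,6-bis(triisopropylsilyloxy)phenyl}ethanone
Product: 14 2-diazo-1-{2-[5-(2-methylbut-3-en-2-yl)-2,4-bis(triisopropylsilyloxy)benzyloxy]-3-(3-methylbut-2-en-1-yl)-4,6-bis(triisopropylsilyloxy)phenyl}ethanone, via trifluoroacetyl ketone 13 (not isolated)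
Conditions: LiN(SiMe3)2, THF, −78 °C; CF3CO2CH2CF3; cold 1 M HCl work-up; then p-ABSA, Et3N, H2O (1 equiv), MeCN, rt
Reagents that add atoms: 2,2,2-trifluoroethyl trifluoroacetate, O=C(OCC(F)(F)F)C(F)(F)F (its CF3CO group is held in 13 only); 4-acetamidobenzenesulfonyl azide, CC(=O)Nc1ccc(cc1)S(=O)(=O)N=[N+]=[N-] (two nitrogen atoms in 14)
Why: Detrifluoroacetylative diazo transfer (a Regitz-type transfer to an activated ketone): Claisen condensation of the lithium enolate gives the 1,3-diketone, which takes up the diazo group from the sulfonyl azide and loses the trifluoroacetyl group as the N-sulfonyl amide; nothing acidic or strongly nucleophilic touches the silyl ethers or alkenes.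

Step 10
Reactants: 14 2-diazo-1-{2-[5-(2-methylbut-3-en-2-yl)-2,4-bis(triisopropylsilyloxy)benzyloxy]-3-(3-methylbut-2-en-1-yl)-4,6-bis(triisopropylsilyloxy)phenyl}ethanone
Product: 15 (2S)-2-[5-(2-methylbut-3-en-2-yl)-2,4-bis(triisopropylsilyloxy)phenyl]-8-(3-methylbut-2-en-1-yl)-5,7-bis(triisopropylsilyloxy)chroman-4-one
Conditions: Rh2(PTTL)4 (2 mol%, enantiomer as required for the 2S configuration), CH2Cl2, 0 °C, 14 added over 2 h
Reagents that add atoms: none
Why: Loss of N2 from 14 on Rh2(PTTL)4 gives an electrophilic carbene at C3, which inserts into one of the two enantiotopic hydrogens of the O1–CH2–aryl group through a three-centre, hydride-transfer-like transition state and so forms C2–C3. The closest known reaction type is the enantioselective intramolecular C–H insertion of 2-alkoxyaryl diazo ketones to 2-substituted chroman-4-ones under chiral Rh2(O2CR)4 catalysts (divalent rhodium). Ring C closes in a 1,6-insertion mode: the six-membered ring of C3, C4, C4a, C8a, O1 and C2 forms by C–C bond formation at the carbon alpha to oxygen, and no five-membered alternative exists because the aromatic carbon C8a bears no hydrogen. The C2 stereocentre is set by the catalyst alone: the phthalimido walls of the tert-leucinate ligands form a chiral pocket around the carbene that should let only one benzylic hydrogen reach the carbene carbon with the bulky ring B turned away from the ligands. The step needs C–H insertion to win over attack of O1 on the carbene (oxonium ylide, then 1,2-benzyl shift with ring contraction) and over attack of O5. The substrate helps in four ways: O1 and the ortho and para silyloxy groups of ring B make the benzylic C–H hydridic, the 8-prenyl group presses the benzyloxy group towards the carbene, the triisopropylsilyl group screens O5 and offers no C–H alpha to oxygen, and a carboxylate of divalent rhodium should favour insertion where Cu(hfacac)2 (divalent copper) would favour the ylide. Slow addition at high dilution should suppress carbene dimerisation and intermolecular cyclopropanation of the side-chain alkenes, which the carbene cannot reach within the molecule.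

Step 11
Reactants: 15 (2S)-2-[5-(2-methylbut-3-en-2-yl)-2,4-bis(triisopropylsilyloxy)phenyl]-8-(3-methylbut-2-en-1-yl)-5,7-bis(triisopropylsilyloxy)chroman-4-one
Product: 16 (2S)-2-[2,4-dihydroxy-5-(2-methylbut-3-en-2-yl)phenyl]-5,7-dihydroxy-8-(3-methylbut-2-en-1-yl)chroman-4-one (AChE-IN-17)
Conditions: Bu4NF, AcOH (1:1, 5 equiv), THF, 0 °C → rt
Reagents that add atoms: none
Why: Fluoride-induced cleavage of aryl silyl ethers; acetic acid protonates each phenoxide as it forms, so the retro-oxa-Michael opening that would racemise C2 should not start, and no acid strong enough to cyclise the side chains onto their neighbouring phenols is present.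

## Compound list

1 | 2,4,6-trihydroxyacetophenone | CC(=O)c1c(O)cc(O)cc1O | starting material
2 | prenyl bromide (1-bromo-3-methylbut-2-ene) | CC(C)=CCBr | starting material
3 | 1-[2,4,6-trihydroxy-3-(3-methylbut-2-en-1-yl)phenyl]ethanone | CC(=O)c1c(O)cc(O)c(CC=C(C)C)c1O | intermediate
4 | 1-[2-hydroxy-3-(3-methylbut-2-en-1-yl)-4,6-bis(triisopropylsilyloxy)phenyl]ethanone | CC(=O)c1c(O[Si](C(C)C)(C(C)C)C(C)C)cc(O[Si](C(C)C)(C(C)C)C(C)C)c(CC=C(C)C)c1O | intermediate
5 | 2,4-dihydroxybenzaldehyde | O=Cc1ccc(O)cc1O | starting material
6 | 2-hydroxy-4-(3-methylbut-2-en-1-yloxy)benzaldehyde | O=Cc1ccc(OCC=C(C)C)cc1O | intermediate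
7 | 4-(3-methylbut-2-en-1-yloxy)-2-(triisopropylsilyloxy)benzaldehyde | O=Cc1ccc(OCC=C(C)C)cc1O[Si](C(C)C)(C(C)C)C(C)C | intermediate
8 | 5-(2-methylbut-3-en-2-yl)-2-(triisopropylsilyloxy)-4-(trimethylsilyloxy)benzaldehyde | O=Cc1cc(C(C)(C)C=C)c(O[Si](C)(C)C)cc1O[Si](C(C)C)(C(C)C)C(C)C | intermediate
9 | 4-hydroxy-5-(2-methylbut-3-en-2-yl)-2-(triisopropylsilyloxy)benzaldehyde | O=Cc1cc(C(C)(C)C=C)c(O)cc1O[Si](C(C)C)(C(C)C)C(C)C | intermediate
10 | 5-(2-methylbut-3-en-2-yl)-2,4-bis(triisopropylsilyloxy)benzaldehyde | O=Cc1cc(C(C)(C)C=C)c(O[Si](C(C)C)(C(C)C)C(C)C)cc1O[Si](C(C)C)(C(C)C)C(C)C | intermediate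
11 | [5-(2-methylbut-3-en-2-yl)-2,4-bis(triisopropylsilyloxy)phenyl]methanol | OCc1cc(C(C)(C)C=C)c(O[Si](C(C)C)(C(C)C)C(C)C)cc1O[Si](C(C)C)(C(C)C)C(C)C | intermediate
12 | 1-{2-[5-(2-methylbut-3-en-2-yl)-2,4-bis(triisopropylsilyloxy)benzyloxy]-3-(3-methylbut-2-en-1-yl)-4,6-bis(triisopropylsilyloxy)phenyl}ethanone | CC(=O)c1c(O[Si](C(C)C)(C(C)C)C(C)C)cc(O[Si](C(C)C)(C(C)C)C(C)C)c(CC=C(C)C)c1OCc1cc(C(C)(C)C=C)c(O[Si](C(C)C)(C(C)C)C(C)C)cc1O[Si](C(C)C)(C(C)C)C(C)C | intermediate
13 | 4,4,4-trifluoro-1-{2-[5-(2-methylbut-3-en-2-yl)-2,4-bis(triisopropylsilyloxy)benzyloxy]-3-(3-methylbut-2-en-1-yl)-4,6-bis(triisopropylsilyloxy)phenyl}butane-1,3-dione | O=C(CC(=O)C(F)(F)F)c1c(O[Si](C(C)C)(C(C)C)C(C)C)cc(O[Si](C(C)C)(C(C)C)C(C)C)c(CC=C(C)C)c1OCc1cc(C(C)(C)C=C)c(O[Si](C(C)C)(C(C)C)C(C)C)cc1O[Si](C(C)C)(C(C)C)C(C)C | intermediate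
14 | 2-diazo-1-{2-[5-(2-methylbut-3-en-2-yl)-2,4-bis(triisopropylsilyloxy)benzyloxy]-3-(3-methylbut-2-en-1-yl)-4,6-bis(triisopropylsilyloxy)phenyl}ethanone | [N-]=[N+]=CC(=O)c1c(O[Si](C(C)C)(C(C)C)C(C)C)cc(O[Si](C(C)C)(C(C)C)C(C)C)c(CC=C(C)C)c1OCc1cc(C(C)(C)C=C)c(O[Si](C(C)C)(C(C)C)C(C)C)cc1O[Si](C(C)C)(C(C)C)C(C)C | intermediate
15 | (2S)-2-[5-(2-methylbut-3-en-2-yl)-2,4-bis(triisopropylsilyloxy)phenyl]-8-(3-methylbut-2-en-1-yl)-5,7-bis(triisopropylsilyloxy)chroman-4-one | C=CC(C)(C)c1cc([C@@H]2CC(=O)c3c(O[Si](C(C)C)(C(C)C)C(C)C)cc(O[Si](C(C)C)(C(C)C)C(C)C)c(CC=C(C)C)c3O2)c(O[Si](C(C)C)(C(C)C)C(C)C)cc1O[Si](C(C)C)(C(C)C)C(C)C | intermediate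
16 | (2S)-2-[2,4-dihydroxy-5-(2-methylbut-3-en-2-yl)phenyl]-5,7-dihydroxy-8-(3-methylbut-2-en-1-yl)chroman-4-one (AChE-IN-17) | C=CC(C)(C)c1cc([C@@H]2CC(=O)c3c(O)cc(O)c(CC=C(C)C)c3O2)c(O)cc1O | target

## Step count and least certain steps

Total: 11 steps, each one-pot sequence counted as one. Longest linear sequence: 9 steps (5 to 16 through steps 3 to 11); the ring A branch (steps 1 and 2) joins at step 8.

**Step 10 (key step).** The most likely failures are diversion of the carbene through attack of O1, oxonium ylide formation and 1,2-shift of the very electron-rich benzyl group, and incomplete discrimination between the two enantiotopic benzylic hydrogens, because a carbene with only one acceptor group is highly reactive and reacts early. The fallback sets out from 4 and 10 and returns at 15.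
- Aldol condensation of the dianion of 4 with 10 (LiN(SiMe3)2, THF, −78 °C → rt) would give the 2'-hydroxychalcone (E)-1-[2-hydroxy-3-(3-methylbut-2-en-1-yl)-4,6-bis(triisopropylsilyloxy)phenyl]-3-[5-(2-methylbut-3-en-2-yl)-2,4-bis(triisopropylsilyloxy)phenyl]prop-2-en-1-one F1.
- Oxa-Michael ring closure (NaOAc, EtOH, heat) would give the racemic flavanone F2.
- Kinetic resolution by asymmetric transfer hydrogenation (HCO2H–Et3N) with the catalyst enantiomer that consumes the 2R ketone, expected by analogy with chroman-4-one reductions to be RuCl[(R,R)-TsDPEN](p-cymene), would convert that half into the cis-(2R,4R)-flavan-4-ol F3. This is separable from the unreacted 2S ketone, which is 15.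

**Step 5.** The allyl unit may migrate to C3 instead of C5, and the freed ortho-(1,1-dimethylallyl)phenol may rearrange further (abnormal Claisen) or close onto its alkene if silyl trapping is slower than these processes at 180 °C. The fallback sets out from 5 and returns at 10.
- Bromination (Br2, AcOH) would give 5-bromo-2,4-dihydroxybenzaldehyde F4.
- Silylation (TIPSOTf, 2,6-lutidine) would give 5-bromo-2,4-bis(triisopropylsilyloxy)benzaldehyde F5.
- Suzuki–Miyaura coupling with prenylboronic acid pinacol ester, using Pd(OAc)2 with a biaryl phosphine ligand chosen for bond formation through the γ-carbon of the allyl unit and K3PO4 in aqueous THF, would install the 1,1-dimethylallyl group at the carbon that carried bromine and give 10. The ligand would have to be selected for branched selectivity.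

**Step 8.** The chelated phenol, flanked by two ortho substituents, may be alkylated too slowly, and the activated electron-rich benzylic alcohol may ionise, leading to C-benzylation or self-condensation. The fallback sets out from 11 and returns at 12.
- Appel reaction (CBr4, PPh3, CH2Cl2, 0 °C) would give 1-(bromomethyl)-5-(2-methylbut-3-en-2-yl)-2,4-bis(triisopropylsilyloxy)benzene F6.
- Used at once without purification, F6 would alkylate 4 under Williamson conditions (K2CO3, acetone, rt) to give 12.

**Step 1.** Over-alkylation and O-alkylation of the ambident anion of 1 may leave little of the mono-C-prenyl product. The fallback sets out from 1 and returns at 4.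
- Bis-silylation (TIPSCl, imidazole, DMF) would give 1-[2-hydroxy-4,6-bis(triisopropylsilyloxy)phenyl]ethanone F7.
- Tsuji–Trost O-alkylation with methyl 2-methylbut-3-en-2-yl carbonate and Pd(PPh3)4 (zerovalent palladium) in THF would give the tertiary allyl aryl ether 1-[2-(2-methylbut-3-en-2-yloxy)-4,6-bis(triisopropylsilyloxy)phenyl]ethanone F8.
- Aromatic Claisen rearrangement (toluene, 110 °C) would move the allyl unit, with inversion, to the only free ortho carbon and give 4 with its prenyl group next to the free hydroxyl.

## Further compounds

F1 | step 10 | (E)-1-[2-hydroxy-3-(3-methylbut-2-en-1-yl)-4,6-bis(triisopropylsilyloxy)phenyl]-3-[5-(2-methylbut-3-en-2-yl)-2,4-bis(triisopropylsilyloxy)phenyl]prop-2-en-1-one | C=CC(C)(C)c1cc(/C=C/C(=O)c2c(O[Si](C(C)C)(C(C)C)C(C)C)cc(O[Si](C(C)C)(C(C)C)C(C)C)c(CC=C(C)C)c2O)c(O[Si](C(C)C)(C(C)C)C(C)C)cc1O[Si](C(C)C)(C(C)C)C(C)C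
F2 | step 10 | racemic 2-[5-(2-methylbut-3-en-2-yl)-2,4-bis(triisopropylsilyloxy)phenyl]-8-(3-methylbut-2-en-1-yl)-5,7-bis(triisopropylsilyloxy)chroman-4-one | C=CC(C)(C)c1cc(C2CC(=O)c3c(O[Si](C(C)C)(C(C)C)C(C)C)cc(O[Si](C(C)C)(C(C)C)C(C)C)c(CC=C(C)C)c3O2)c(O[Si](C(C)C)(C(C)C)C(C)C)cc1O[Si](C(C)C)(C(C)C)C(C)C
F3 | step 10 | (2R,4R)-2-[5-(2-methylbut-3-en-2-yl)-2,4-bis(triisopropylsilyloxy)phenyl]-8-(3-methylbut-2-en-1-yl)-5,7-bis(triisopropylsilyloxy)chroman-4-ol | C=CC(C)(C)c1cc([C@H]2C[C@@H](O)c3c(O[Si](C(C)C)(C(C)C)C(C)C)cc(O[Si](C(C)C)(C(C)C)C(C)C)c(CC=C(C)C)c3O2)c(O[Si](C(C)C)(C(C)C)C(C)C)cc1O[Si](C(C)C)(C(C)C)C(C)C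
F4 | step 5 | 5-bromo-2,4-dihydroxybenzaldehyde | O=Cc1cc(Br)c(O)cc1O
F5 | step 5 | 5-bromo-2,4-bis(triisopropylsilyloxy)benzaldehyde | O=Cc1cc(Br)c(O[Si](C(C)C)(C(C)C)C(C)C)cc1O[Si](C(C)C)(C(C)C)C(C)C
F6 | step 8 | 1-(bromomethyl)-5-(2-methylbut-3-en-2-yl)-2,4-bis(triisopropylsilyloxy)benzene | BrCc1cc(C(C)(C)C=C)c(O[Si](C(C)C)(C(C)C)C(C)C)cc1O[Si](C(C)C)(C(C)C)C(C)C
F7 | step 1 | 1-[2-hydroxy-4,6-bis(triisopropylsilyloxy)phenyl]ethanone | CC(=O)c1c(O)cc(O[Si](C(C)C)(C(C)C)C(C)C)cc1O[Si](C(C)C)(C(C)C)C(C)C
F8 | step 1 | 1-[2-(2-methylbut-3-en-2-yloxy)-4,6-bis(triisopropylsilyloxy)phenyl]ethanone | CC(=O)c1c(OC(C)(C)C=C)cc(O[Si](C(C)C)(C(C)C)C(C)C)cc1O[Si](C(C)C)(C(C)C)C(C)C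
A1 | alternative 1 | (2S,4S)-2-[2,4-bis(methoxymethoxy)-5-(2-methylbut-3-en-2-yl)phenyl]-5,7-bis(methoxymethoxy)-8-(3-methylbut-2-en-1-yl)chroman-4-ol | C=CC(C)(C)c1cc([C@@H]2C[C@H](O)c3c(OCOC)cc(OCOC)c(CC=C(C)C)c3O2)c(OCOC)cc1OCOC
A2 | alternative 1 | 2-{(1S,3S)-3-[2,4-bis(methoxymethoxy)-5-(2-methylbut-3-en-2-yl)phenyl]-1,3-dihydroxypropyl}-3,5-bis(methoxymethoxy)-6-(3-methylbut-2-en-1-yl)phenyl trifluoromethanesulfonate | C=CC(C)(C)c1cc([C@@H](O)C[C@H](O)c2c(OCOC)cc(OCOC)c(CC=C(C)C)c2OS(=O)(=O)C(F)(F)F)c(OCOC)cc1OCOC
A3 | alternative 2 | 2-[(2S,4S)-5,7-bis(tert-butyldimethylsilyloxy)-4-methoxy-8-(3-methylbut-2-en-1-yl)chroman-2-yl]-5-(tert-butyldimethylsilyloxy)-4-(2-methylbut-3-en-2-yl)phenol | C=CC(C)(C)c1cc([C@@H]2C[C@H](OC)c3c(O[Si](C)(C)C(C)(C)C)cc(O[Si](C)(C)C(C)(C)C)c(CC=C(C)C)c3O2)c(O)cc1O[Si](C)(C)C(C)(C)C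
A4 | alternative 2 | 2-hydroxy-3-(3-methylbut-2-en-1-yl)-4,6-bis(tert-butyldimethylsilyloxy)benzaldehyde | O=Cc1c(O[Si](C)(C)C(C)(C)C)cc(O[Si](C)(C)C(C)(C)C)c(CC=C(C)C)c1O
A5 | alternative 2 | 5-(tert-butyldimethylsilyloxy)-2-ethenyl-4-(2-methylbut-3-en-2-yl)phenol | C=Cc1cc(C(C)(C)C=C)c(O[Si](C)(C)C(C)(C)C)cc1O
A6 | alternative 3 | (2S)-2-[2,4-diacetoxy-5-(2-methylbut-3-en-2-yl)phenyl]-5,7-bis(tert-butyldimethylsilyloxy)-8-(3-methylbut-2-en-1-yl)chroman-4-one | C=CC(C)(C)c1cc([C@@H]2CC(=O)c3c(O[Si](C)(C)C(C)(C)C)cc(O[Si](C)(C)C(C)(C)C)c(CC=C(C)C)c3O2)c(OC(C)=O)cc1OC(C)=O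
A7 | alternative 3 | (3S)-3-[2,4-diacetoxy-5-(2-methylbut-3-en-2-yl)phenyl]-3-[3,5-bis(tert-butyldimethylsilyloxy)-2-(3-methylbut-2-en-1-yl)phenoxy]propanoic acid | C=CC(C)(C)c1cc([C@H](CC(=O)O)Oc2cc(O[Si](C)(C)C(C)(C)C)cc(O[Si](C)(C)C(C)(C)C)c2CC=C(C)C)c(OC(C)=O)cc1OC(C)=O
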